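**Compound numbers.** Numbers 1–21 are fixed by the forward route and used in every section. 15 is the acid that enters the key step, 16 its mixed anhydride, 17 the chromone it gives, and 21 is eriosemaone D.

## The problem

Eriosemaone D (21) is an isoflavone: a 4H-chromen-4-one (rings A and C) bonded through C3 to C6 of a 7-hydroxy-2,2-dimethyl-2H-chromene (ring B with its fused pyran, ring D). It has no stereocentre, so the task is one of connectivity, oxygenation pattern and functional-group tolerance.

Ring A carries the phloroglucinol pattern (O1, 5-OH, 7-OH). Ring B carries a resorcinol pattern in which one oxygen is locked in the dimethylpyran and the other is free, ortho to the C3–aryl bond.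

The fragile parts are three:
- The chromene C3=C4 bond of ring D adds acid and is hydrogenated easily.
- C2 of the pyranone is open to hydroxide.
- The free ring-B phenol sits next to C2 and can be cyclised onto it by oxidants.

Three phenols must therefore be masked while the skeleton is built and released without harming the chromene.

The feature that makes the key step possible is that the C4 carbonyl is bonded to C4a, which lies ortho to O1 and to the C5 oxygen and para to the C7 oxygen. An acyl electrophile tethered through O1–C2=C3 thus meets the most nucleophilic carbon of ring A. Because a 3,5-dioxygenated phenoxy group has two equivalent ortho carbons, the closure has no regiochemical choice to make.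

## Retrosynthesis

**21 ⇐ 20 ⇐ 19 (ring D alkene last).** The three acetyl–oxygen bonds of 20 are cut first, then the chromene C3=C4 bond is taken back to the saturated chroman 19. Carrying ring D as a chroman removes the only acid- and hydrogen-sensitive group from every earlier intermediate. The price is a late dehydrogenation that must find the benzylic C4–H faster than anything else. Acetates are chosen for that step because free phenols would be oxidised.

**19 ⇐ 18 ⇐ 17 (protecting-group exchange).** The acetates of 19 come from triol 18, and 18 from the tribenzyl ether 17 by cleavage of three O–benzyl bonds. Benzyl ethers suit the ring-forming chemistry because they are electron-releasing and stable to acid and base. Acetates suit the oxidation. The forward hydrogenolysis has to stop before the C2=C3 bond of the pyranone is touched, which the saturated ring D makes easier to arrange.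

**17 ⇐ 15 via 16 (C4–C4a, the key cut).** Cutting the bond between the carbonyl carbon and ring A gives the acyclic aryloxyacrylic acid 15. Two neighbouring cuts were weighed against it:
- O1–C2/C2–C3 (deoxybenzoin route) needs a phloroglucinol ketone with one free ortho hydroxyl.
- C3–aryl (cross-coupling) needs a 3-halochromone and a ring-B organometallic.

The chosen cut is the only one that turns ring A into a symmetric ether, so no ring-A oxygen has to be differentiated. The forward reaction must be an intramolecular acylation through the mixed anhydride 16, mild enough for three benzyl ethers.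

**15 ⇐ 14 ⇐ 12 + 13 (O1–C2).** After the ester 14 is unmasked from the acid, the vinyl ether C–O bond is cut to the symmetric phenol 13 and the enol tosylate 12. A cut at the acrylate–aryl bond instead would need a halogenated aryloxyacrylate, which cannot be made cleanly beside so electron-rich a ring. The forward step is an addition–elimination at the β-carbon and must favour O- over C-attack of the phenoxide.

**12 ⇐ 11 ⇐ 9 + 10 (C2–C3).** The tosylate is the activated enol of 11, and the hydroxymethylene carbon of 11 (future C2) comes from ethyl formate 10 by Claisen condensation with the arylacetate 9. This reduces the problem to a plain arylacetic ester. The condensation is driven by the acidity of its product.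

**9 ⇐ 6 + 7 via 8; 6 ⇐ 5 ⇐ 4 (aryl–CH2 bond).** The bond between ring B and the acetate carbon (future C3) is cut to aryl bromide 6 and the zinc enolate 8 of ethyl bromoacetate 7. Routes through an acetophenone and an oxidative rearrangement are no shorter and use harsher reagents. Bromide 6 follows from benzyl ether 5 and phenol 4; the bromination must go para to the ring oxygen, at C6 rather than C8.

**4 ⇐ 1 + 2 via 3 (ring D).** The chroman C4–C4a and O1–C2 bonds (chroman numbering) are cut to resorcinol 1 and the tertiary allylic alcohol 2. Prenylation to 3 and ring closure decide in one operation which resorcinol oxygen enters the pyran and which stays free. Control of mono- against bis-alkylation is asked of the forward reaction.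

## Roads not taken

**Alternative 1:** Ring A is cut at C4a–C5 and C8–C8a. Forward, the bis-silyloxy diene A3 would add across the sulfinyl-bearing double bond of the 3-aryl-5-sulfinylpyranone A2. Loss of the sulfinyl and methoxy groups would then aromatise the adduct to A1, with both ring-A hydroxyls free.
- Merits: ring A arrives unprotected, the chromene is present from the start and never meets strong acid, hydrogen or a quinone oxidant, and only one acetal remains to be removed. In endgame length this road is clearly better than the chosen one.
- Weak points: A2 is a pyran-4-one carrying two different substituents on its two α-carbons, each installed separately on a small heterocycle that nucleophiles open readily. A pyranone double bond is a reluctant dienophile, and the regiochemistry rests on the polarising effect of the sulfinyl group alone. The last acetal removal still exposes the chromene to acid.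
- Against this the chosen plan sets cheap aromatic building blocks, a ring A that is bought and not made, and a closure with no regiochemical question. It pays with a four-step endgame.

**Alternative 2:** Ring C is cut at C3–C4. Forward, an N-heterocyclic carbene would convert the ring-A aldehyde of the keto aldehyde A5 into an acyl anion equivalent that adds to the tethered aryl ketone, giving the racemic 3-hydroxychromanone A4.
- Merits: the conditions are mildly basic and compatible with an unmasked chromene, and A5 is assembled convergently by O-alkylation. In these respects it is gentler than a Friedel–Crafts acylation.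
- Weak points: the aldehyde of A5 is flanked by two ortho oxygens and is strongly electron-rich, both of which slow formation of the acyl anion equivalent. The acceptor ketone is also hindered and electron-rich. A4 carries a tertiary carbinol stereocentre that must be destroyed by dehydration to reach the isoflavone, so a step and some acid exposure are spent on nothing. A5 also needs one phloroglucinol oxygen differentiated from the other two and an α-functionalised ketone made beside the chromene alkene.
- The chosen plan reaches the chromone oxidation level directly and keeps ring A symmetric to the end. It gives up the comfort of carrying the chromene intact.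

**Alternative 3:** Ring B is cut at four bonds. Forward, irradiation of the chromonyl diazo enone A7 with the siloxyalkyne A8 would trigger Wolff rearrangement, [2+2] addition, ring opening and electrocyclisation to the prenylated phenol A6.
- Merits: the two ring-B oxygens emerge differentiated, with the prenyl group ortho to the free one, so oxidative cyclisation to the chromene is direct and regiochemically unambiguous. That is a cleaner answer to ring-B regiochemistry than electrophilic substitution of resorcinol.
- Weak points: the cascade builds a benzene ring that resorcinol supplies at no cost. A7 is a sensitive, multi-step diazo compound whose skipped diene can slip into conjugation. The chromone is itself a light-absorbing enone that can compete in the photochemical step. A8 must be prepared, and silyl and acetal removal with the chromene present still follow.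
- The chosen plan answers the regiochemical advantage with a one-step chroman synthesis and a selective bromination, and is far shorter in total.

Key step: step 9

Assumption: the push–pull alkenes 11, 12, 14, 15 and 16 are drawn as the Z isomers expected from chelation-controlled tosylation and retentive vinylic substitution. Any E isomer carried along is expected to converge in step 9, because the aryloxyacrylic anhydride equilibrates under acid.

## Route

Step 1
Reactants: 1 resorcinol (in excess); 2 2-methylbut-3-en-2-ol
Product: 4 2,2-dimethylchroman-7-ol, via 4-prenylresorcinol 3 (not isolated)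
Conditions: Amberlyst 15, THF, 65 °C
Reagents that add atoms: none
Why: Acid-catalysed Friedel–Crafts prenylation at C4 of resorcinol (para to one hydroxyl, ortho to the other), then Markovnikov hydroalkoxylation of the prenyl alkene by the ortho hydroxyl closes the chroman; excess resorcinol limits double annulation.

Step 2
Reactants: 4 2,2-dimethylchroman-7-ol
Product: 5 7-(benzyloxy)-2,2-dimethylchroman
Conditions: BnBr, K2CO3, DMF, rt to 60 °C
Reagents that add atoms: benzyl bromide, BrCc1ccccc1
Why: Williamson ether synthesis on the only phenol.

Step 3
Reactants: 5 7-(benzyloxy)-2,2-dimethylchroman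
Product: 6 7-(benzyloxy)-6-bromo-2,2-dimethylchroman
Conditions: NBS, MeCN, 0 °C to rt
Reagents that add atoms: N-bromosuccinimide, O=C1CCC(=O)N1Br
Why: Electrophilic aromatic bromination; C6 is para to the ring oxygen and ortho to the benzyloxy group, whereas C8 lies between two oxygens and is more hindered, and the polar medium suppresses radical benzylic bromination.

Step 4
Reactants: 6 7-(benzyloxy)-6-bromo-2,2-dimethylchroman; 7 ethyl bromoacetate
Product: 9 ethyl 2-[7-(benzyloxy)-2,2-dimethylchroman-6-yl]acetate, via BrZnCH2CO2Et 8 (not isolated)
Conditions: 7, Zn dust (TMSCl-activated), THF, 40 °C; then 6, Pd2(dba)3 (cat.), XPhos (cat.), THF, 60 °C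
Reagents that add atoms: none
Why: Palladium-catalysed α-arylation of a zinc ester enolate (Reformatsky–Negishi coupling): oxidative addition of zerovalent palladium to the C–Br bond, transmetalation from zinc and reductive elimination; the weakly basic zinc enolate avoids Claisen self-condensation and diarylation.

Step 5
Reactants: 9 ethyl 2-[7-(benzyloxy)-2,2-dimethylchroman-6-yl]acetate; 10 ethyl formate
Product: 11 ethyl (Z)-2-[7-(benzyloxy)-2,2-dimethylchroman-6-yl]-3-hydroxyacrylate
Conditions: NaH, 10 (excess), EtOH (cat.), THF, 0 °C to rt; then cold aq. HCl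
Reagents that add atoms: none
Why: Crossed Claisen condensation (α-formylation) with a non-enolisable formate, pulled to completion by deprotonation of the product; acidification gives the hydrogen-bonded Z enol.

Step 6
Reactants: 11 ethyl (Z)-2-[7-(benzyloxy)-2,2-dimethylchroman-6-yl]-3-hydroxyacrylate
Product: 12 ethyl (Z)-2-[7-(benzyloxy)-2,2-dimethylchroman-6-yl]-3-(tosyloxy)acrylate
Conditions: TsCl, N-methylimidazole, LiOH, toluene, 0 °C to rt
Reagents that add atoms: p-toluenesulfonyl chloride, Cc1ccc(cc1)S(Cl)(=O)=O
Why: Stereoselective enol tosylation by the N-sulfonylimidazolium formed from TsCl and N-methylimidazole; the lithium-chelated enolate should place the sulfonate cis to the ester (Z), whereas an amine base would favour E.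

Step 7
Reactants: 12 ethyl (Z)-2-[7-(benzyloxy)-2,2-dimethylchroman-6-yl]-3-(tosyloxy)acrylate; 13 3,5-dibenzyloxyphenol
Product: 14 ethyl (Z)-3-[3,5-bis(benzyloxy)phenoxy]-2-[7-(benzyloxy)-2,2-dimethylchroman-6-yl]acrylate
Conditions: Cs2CO3, MeCN, rt to 40 °C
Reagents that add atoms: none
Why: Nucleophilic vinylic substitution by addition–elimination: the phenoxide adds to the β-carbon of the acrylate and tosylate leaves from the ester enolate, normally with retention; a cesium phenoxide in a polar aprotic solvent favours O- over C-attack.

Step 8
Reactants: 14 ethyl (Z)-3-[3,5-bis(benzyloxy)phenoxy]-2-[7-(benzyloxy)-2,2-dimethylchroman-6-yl]acrylate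
Product: 15 (Z)-3-[3,5-bis(benzyloxy)phenoxy]-2-[7-(benzyloxy)-2,2-dimethylchroman-6-yl]acrylic acid
Conditions: LiOH, THF/MeOH/H2O, rt to 40 °C; then cold dilute HCl to pH 3
Reagents that add atoms: lithium hydroxide (supplies the carboxyl oxygen), [Li+].[OH-]
Why: Saponification at the ester carbonyl, as in the classical preparation of aryloxyacrylic acids for chromone synthesis; the β-aryloxyacrylate is a vinylogous carbonate, and cold, brief acidification spares the enol ether.

Step 9
Reactants: 15 (Z)-3-[3,5-bis(benzyloxy)phenoxy]-2-[7-(benzyloxy)-2,2-dimethylchroman-6-yl]acrylic acid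
Product: 17 5,7-bis(benzyloxy)-3-[7-(benzyloxy)-2,2-dimethylchroman-6-yl]-4H-chromen-4-one, via mixed trifluoroacetic anhydride 16 (not isolated)
Conditions: TFAA, CH2Cl2, 0 °C to rt
Reagents that add atoms: none
Why: TFAA converts acid 15 into the mixed anhydride 16, whose acyl carbon, further polarised by the trifluoroacetic acid set free, acts as an acylium equivalent. The ortho carbon of the phenoxy ring (future C4a), ortho or para to all three ring-A oxygens, attacks it, and the Wheland intermediate loses a proton to give the chromone; this is an intramolecular Friedel–Crafts acylation, and the cyclisation of 3-aryloxyacrylic acids to chromones is the closest known reaction type. Ring C closes as a six-membered ring in the 6-exo-trig sense at the acyl carbon (the C=O stays outside the new ring), and five of its six atoms are already coplanar in the Z acrylate. No stereocentre is formed. Site selectivity is settled by the substrate: both ortho carbons of the 3,5-dibenzyloxyphenoxy group are equivalent, the para carbon cannot reach the acyl carbon, and ring B could only close a four-membered ring. The Z geometry places the acyl group cis to the aryloxy group; an E isomer should equilibrate by reversible protonation at the α-carbon through the oxocarbenium ion at C2. Selectivity against intermolecular trifluoroacetylation of ring A rests on the intramolecular rate at moderate dilution, and the benzyl ethers and the saturated ring D are inert to trifluoroacetic acid at this temperature.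

Step 10
Reactants: 17 5,7-bis(benzyloxy)-3-[7-(benzyloxy)-2,2-dimethylchroman-6-yl]-4H-chromen-4-one
Product: 18 5,7-dihydroxy-3-(7-hydroxy-2,2-dimethylchroman-6-yl)-4H-chromen-4-one
Conditions: H2 (1 atm), 10% Pd/C, EtOAc/MeOH, rt, stopped after three equivalents of H2
Reagents that add atoms: none
Why: Catalytic hydrogenolysis of three benzyl aryl ethers; ring D has no reducible alkene, and the vinylogous-ester C2=C3 bond of the chromone is reduced much more slowly than benzyl ethers are cleaved.

Step 11
Reactants: 18 5,7-dihydroxy-3-(7-hydroxy-2,2-dimethylchroman-6-yl)-4H-chromen-4-one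
Product: 19 3-(7-acetoxy-2,2-dimethylchroman-6-yl)-4-oxo-4H-chromene-5,7-diyl diacetate
Conditions: Ac2O, pyridine, DMAP (cat.), rt
Reagents that add atoms: acetic anhydride, CC(=O)OC(C)=O
Why: Peracetylation with nucleophilic catalysis, including the chelated 5-hydroxyl; masking the phenols prevents their oxidation and the oxidative cyclisation of the ring-B phenol onto C2 in the next step.

Step 12
Reactants: 19 3-(7-acetoxy-2,2-dimethylchroman-6-yl)-4-oxo-4H-chromene-5,7-diyl diacetate
Product: 20 3-(7-acetoxy-2,2-dimethyl-2H-chromen-6-yl)-4-oxo-4H-chromene-5,7-diyl diacetate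
Conditions: DDQ, 1,4-dioxane, reflux
Reagents that add atoms: none
Why: Quinone dehydrogenation of a 2,2-dimethylchroman: hydride abstraction from benzylic C4 gives a cation stabilised through the arene by the ring oxygen, and loss of a C3 proton gives the 2H-chromene; the quaternary C2 stops the oxidation there.

Step 13
Reactants: 20 3-(7-acetoxy-2,2-dimethyl-2H-chromen-6-yl)-4-oxo-4H-chromene-5,7-diyl diacetate
Product: 21 eriosemaone D, 5,7-dihydroxy-3-(7-hydroxy-2,2-dimethyl-2H-chromen-6-yl)-4H-chromen-4-one
Conditions: K2CO3 (cat.), MeOH, 0 °C to rt; then aq. NH4Cl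
Reagents that add atoms: none
Why: Base-catalysed methanolysis (transesterification) of three aryl acetates under conditions too mild to open the pyranone or to affect the chromene.

## Compound list

1 | resorcinol | Oc1cccc(O)c1 | starting material
2 | 2-methylbut-3-en-2-ol | CC(C)(O)C=C | starting material
3 | 4-(3-methylbut-2-en-1-yl)benzene-1,3-diol (4-prenylresorcinol) | CC(C)=CCc1ccc(O)cc1O | intermediate
4 | 2,2-dimethylchroman-7-ol | CC1(C)CCc2ccc(O)cc2O1 | intermediate
5 | 7-(benzyloxy)-2,2-dimethylchroman | CC1(C)CCc2ccc(OCc3ccccc3)cc2O1 | intermediate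
6 | 7-(benzyloxy)-6-bromo-2,2-dimethylchroman | CC1(C)CCc2cc(Br)c(OCc3ccccc3)cc2O1 | intermediate
7 | ethyl bromoacetate | CCOC(=O)CBr | starting material
8 | ethyl 2-(bromozincio)acetate, BrZnCH2CO2Et | CCOC(=O)C[Zn]Br | intermediate
9 | ethyl 2-[7-(benzyloxy)-2,2-dimethylchroman-6-yl]acetate | CCOC(=O)Cc1cc2CCC(C)(C)Oc2cc1OCc1ccccc1 | intermediate
10 | ethyl formate | CCOC=O | starting material
11 | ethyl (Z)-2-[7-(benzyloxy)-2,2-dimethylchroman-6-yl]-3-hydroxyacrylate | CCOC(=O)/C(=C\O)c1cc2CCC(C)(C)Oc2cc1OCc1ccccc1 | intermediate
12 | ethyl (Z)-2-[7-(benzyloxy)-2,2-dimethylchroman-6-yl]-3-(tosyloxy)acrylate | CCOC(=O)/C(=C\OS(=O)(=O)c1ccc(C)cc1)c1cc2CCC(C)(C)Oc2cc1OCc1ccccc1 | intermediate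
13 | 3,5-dibenzyloxyphenol | Oc1cc(OCc2ccccc2)cc(OCc2ccccc2)c1 | starting material
14 | ethyl (Z)-3-[3,5-bis(benzyloxy)phenoxy]-2-[7-(benzyloxy)-2,2-dimethylchroman-6-yl]acrylate | CCOC(=O)/C(=C\Oc1cc(OCc2ccccc2)cc(OCc2ccccc2)c1)c1cc2CCC(C)(C)Oc2cc1OCc1ccccc1 | intermediate
15 | (Z)-3-[3,5-bis(benzyloxy)phenoxy]-2-[7-(benzyloxy)-2,2-dimethylchroman-6-yl]acrylic acid | OC(=O)/C(=C\Oc1cc(OCc2ccccc2)cc(OCc2ccccc2)c1)c1cc2CCC(C)(C)Oc2cc1OCc1ccccc1 | intermediate
16 | (Z)-3-[3,5-bis(benzyloxy)phenoxy]-2-[7-(benzyloxy)-2,2-dimethylchroman-6-yl]acrylic trifluoroacetic anhydride | O=C(OC(=O)C(F)(F)F)/C(=C\Oc1cc(OCc2ccccc2)cc(OCc2ccccc2)c1)c1cc2CCC(C)(C)Oc2cc1OCc1ccccc1 | intermediate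
17 | 5,7-bis(benzyloxy)-3-[7-(benzyloxy)-2,2-dimethylchroman-6-yl]-4H-chromen-4-one | O=c1c(-c2cc3CCC(C)(C)Oc3cc2OCc2ccccc2)coc2cc(OCc3ccccc3)cc(OCc3ccccc3)c12 | intermediate
18 | 5,7-dihydroxy-3-(7-hydroxy-2,2-dimethylchroman-6-yl)-4H-chromen-4-one | O=c1c(-c2cc3CCC(C)(C)Oc3cc2O)coc2cc(O)cc(O)c12 | intermediate
19 | 3-(7-acetoxy-2,2-dimethylchroman-6-yl)-4-oxo-4H-chromene-5,7-diyl diacetate | CC(=O)Oc1cc2OC(C)(C)CCc2cc1-c1coc2cc(OC(C)=O)cc(OC(C)=O)c2c1=O | intermediate
20 | 3-(7-acetoxy-2,2-dimethyl-2H-chromen-6-yl)-4-oxo-4H-chromene-5,7-diyl diacetate | CC(=O)Oc1cc2OC(C)(C)C=Cc2cc1-c1coc2cc(OC(C)=O)cc(OC(C)=O)c2c1=O | intermediate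
21 | eriosemaone D, 5,7-dihydroxy-3-(7-hydroxy-2,2-dimethyl-2H-chromen-6-yl)-4H-chromen-4-one | CC1(C)C=Cc2cc(-c3coc4cc(O)cc(O)c4c3=O)c(O)cc2O1 | target

## Step count and least certain steps

Total step count: 13. Longest linear sequence: 13 steps (1 to 21); 7, 10 and 13 enter as purchased materials.

**Step 9 (key step).** The electron-rich ring A may be trifluoroacetylated intermolecularly before it closes. The ortho benzyloxy oxygen of ring B may attack the anhydride with loss of its benzyl group, which is lactonisation to a benzofuranone. The aryl vinyl ether may also be cleaved by acid.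

The fallback gives up the C4–C4a closure and builds ring C by the deoxybenzoin route. It sets out from ester 9, which is saponified to 2-[7-(benzyloxy)-2,2-dimethylchroman-6-yl]acetic acid F1. F1 acylates phloroglucinol (BF3·OEt2, warm) to give 2-[7-(benzyloxy)-2,2-dimethylchroman-6-yl]-1-(2,4,6-trihydroxyphenyl)ethan-1-one F2. One-carbon insertion with DMF, BF3·OEt2 and MsCl closes the pyranone to 3-[7-(benzyloxy)-2,2-dimethylchroman-6-yl]-5,7-dihydroxy-4H-chromen-4-one F3. Hydrogenolysis of its single benzyl ether rejoins the route at 18.

**Step 7.** The phenoxide may attack sulfur instead of carbon, transferring the sulfonyl group. It may react through its ring carbon, since phloroglucinol-type phenoxides are ambident. Reversible addition may also erode the alkene geometry.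

The fallback removes the second electrophilic site. It sets out from enol 11, which is converted with (COCl)2 and DMF (cat.) into the vinylogous acid chloride ethyl (Z)-2-[7-(benzyloxy)-2,2-dimethylchroman-6-yl]-3-chloroacrylate F4. Displacement of chloride by the potassium phenoxide of 13 (K2CO3, DMF), the classical β-chloroacrylate route to aryloxyacrylates, comes back at 14.

**Step 8.** Hydroxide may add to the β-carbon and expel the aryloxide, which is a retro vinylic substitution, instead of attacking the ester carbonyl.

The fallback avoids hydroxide altogether by carrying a tert-butyl ester. It sets out from bromide 6 and proceeds as follows: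
- Coupling with commercial BrZnCH2CO2tBu under the conditions of step 4 gives tert-butyl 2-[7-(benzyloxy)-2,2-dimethylchroman-6-yl]acetate F5.
- Formylation as in step 5 gives tert-butyl (Z)-2-[7-(benzyloxy)-2,2-dimethylchroman-6-yl]-3-hydroxyacrylate F6.
- Tosylation as in step 6 gives tert-butyl (Z)-2-[7-(benzyloxy)-2,2-dimethylchroman-6-yl]-3-(tosyloxy)acrylate F7.
- Substitution with 13 as in step 7 gives tert-butyl (Z)-3-[3,5-bis(benzyloxy)phenoxy]-2-[7-(benzyloxy)-2,2-dimethylchroman-6-yl]acrylate F8.
- Acidolysis (TFA, CH2Cl2, anisole as cation scavenger) returns to the route at acid 15.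

**Step 10.** The C2=C3 bond of the chromone may be reduced further to the isoflavanone, or the 5-O-benzyl group may be cleaved incompletely. The fallback replaces hydrogen by a Lewis-acid dealkylation, which has no reducing agent and which the saturated ring D tolerates. It sets out from 17, uses BCl3 and pentamethylbenzene in CH2Cl2 at −78 °C, and arrives directly at 18 with no new intermediate.

**Step 12.** Hydride abstraction may be slow because the acetylated ring B is a weaker donor, and forcing conditions may lead to over-oxidation or quinone adducts. The fallback installs the alkene by substitution and elimination. It sets out from 19, where radical bromination (NBS, AIBN, PhCF3, 80 °C) at the only benzylic C–H position gives racemic 3-(7-acetoxy-4-bromo-2,2-dimethylchroman-6-yl)-4-oxo-4H-chromene-5,7-diyl diacetate F9. Dehydrobromination with DBU rejoins the route at 20.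

**Step 1.** Alkylation at C2 of resorcinol would give the 5-hydroxy isomer, and double annulation would consume product. The fallback fixes the regiochemistry by acylation. It sets out from 1, which with 3,3-dimethylacrylic acid in MeSO3H/P2O5 gives 7-hydroxy-2,2-dimethylchroman-4-one F10 (acylation para to one hydroxyl, then oxa-Michael closure). Ionic hydrogenation of the aryl ketone (Et3SiH, TFA) comes back at 4.

## Further compounds

F1 | step 9 | 2-[7-(benzyloxy)-2,2-dimethylchroman-6-yl]acetic acid | OC(=O)Cc1cc2CCC(C)(C)Oc2cc1OCc1ccccc1
F2 | step 9 | 2-[7-(benzyloxy)-2,2-dimethylchroman-6-yl]-1-(2,4,6-trihydroxyphenyl)ethan-1-one | O=C(Cc1cc2CCC(C)(C)Oc2cc1OCc1ccccc1)c1c(O)cc(O)cc1O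
F3 | step 9 | 3-[7-(benzyloxy)-2,2-dimethylchroman-6-yl]-5,7-dihydroxy-4H-chromen-4-one | O=c1c(-c2cc3CCC(C)(C)Oc3cc2OCc2ccccc2)coc2cc(O)cc(O)c12
F4 | step 7 | ethyl (Z)-2-[7-(benzyloxy)-2,2-dimethylchroman-6-yl]-3-chloroacrylate | CCOC(=O)/C(=C\Cl)c1cc2CCC(C)(C)Oc2cc1OCc1ccccc1
F5 | step 8 | tert-butyl 2-[7-(benzyloxy)-2,2-dimethylchroman-6-yl]acetate | CC(C)(C)OC(=O)Cc1cc2CCC(C)(C)Oc2cc1OCc1ccccc1
F6 | step 8 | tert-butyl (Z)-2-[7-(benzyloxy)-2,2-dimethylchroman-6-yl]-3-hydroxyacrylate | CC(C)(C)OC(=O)/C(=C\O)c1cc2CCC(C)(C)Oc2cc1OCc1ccccc1
F7 | step 8 | tert-butyl (Z)-2-[7-(benzyloxy)-2,2-dimethylchroman-6-yl]-3-(tosyloxy)acrylate | CC(C)(C)OC(=O)/C(=C\OS(=O)(=O)c1ccc(C)cc1)c1cc2CCC(C)(C)Oc2cc1OCc1ccccc1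
F8 | step 8 | tert-butyl (Z)-3-[3,5-bis(benzyloxy)phenoxy]-2-[7-(benzyloxy)-2,2-dimethylchroman-6-yl]acrylate | CC(C)(C)OC(=O)/C(=C\Oc1cc(OCc2ccccc2)cc(OCc2ccccc2)c1)c1cc2CCC(C)(C)Oc2cc1OCc1ccccc1
F0 | step 10 | none | none
F9 | step 12 | 3-(7-acetoxy-4-bromo-2,2-dimethylchroman-6-yl)-4-oxo-4H-chromene-5,7-diyl diacetate (racemic) | CC(=O)Oc1cc2OC(C)(C)CC(Br)c2cc1-c1coc2cc(OC(C)=O)cc(OC(C)=O)c2c1=O
F10 | step 1 | 7-hydroxy-2,2-dimethylchroman-4-one | CC1(C)CC(=O)c2ccc(O)cc2O1
A1 | alternative 1 | 5,7-dihydroxy-3-[7-(methoxymethoxy)-2,2-dimethyl-2H-chromen-6-yl]-4H-chromen-4-one | COCOc1cc2OC(C)(C)C=Cc2cc1-c1coc2cc(O)cc(O)c2c1=O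
A2 | alternative 1 | 3-[7-(methoxymethoxy)-2,2-dimethyl-2H-chromen-6-yl]-5-(phenylsulfinyl)-4H-pyran-4-one (racemic at sulfur) | COCOc1cc2OC(C)(C)C=Cc2cc1-c1cocc(S(=O)c2ccccc2)c1=O
A3 | alternative 1 | 1-methoxy-1,3-bis(trimethylsilyloxy)buta-1,3-diene | COC(=CC(=C)O[Si](C)(C)C)O[Si](C)(C)C
A4 | alternative 2 | 3-hydroxy-5,7-bis(methoxymethoxy)-3-[7-(methoxymethoxy)-2,2-dimethyl-2H-chromen-6-yl]chroman-4-one (racemic) | COCOc1cc(OCOC)c2C(=O)C(O)(c3cc4C=CC(C)(C)Oc4cc3OCOC)COc2c1
A5 | alternative 2 | 2-{2-[7-(methoxymethoxy)-2,2-dimethyl-2H-chromen-6-yl]-2-oxoethoxy}-4,6-bis(methoxymethoxy)benzaldehyde | O=Cc1c(OCOC)cc(OCOC)cc1OCC(=O)c1cc2C=CC(C)(C)Oc2cc1OCOC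
A6 | alternative 3 | 3-[4-hydroxy-5-(3-methylbut-2-en-1-yl)-2-(triisopropylsilyloxy)phenyl]-5,7-bis(methoxymethoxy)-4H-chromen-4-one | COCOc1cc(OCOC)c2c(c1)occ(-c1cc(CC=C(C)C)c(O)cc1O[Si](C(C)C)(C(C)C)C(C)C)c2=O
A7 | alternative 3 | 3-[(3E)-1-diazo-7-methyl-2-oxoocta-3,6-dien-1-yl]-5,7-bis(methoxymethoxy)-4H-chromen-4-one | COCOc1cc(OCOC)c2c(c1)occ(C(=[N+]=[N-])C(=O)/C=C/CC=C(C)C)c2=O
A8 | alternative 3 | (triisopropylsilyloxy)acetylene | C#CO[Si](C(C)C)(C(C)C)C(C)C
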